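**Plan**
- Retrosynthesis: remove the epoxide oxygen (C8=C9 alkene), cut the C4–isopropyl bond (C4 ketone) and the C6–O ester bond. The remaining hydroazulene carries the pattern C5=C6(O)–C7–C8(CH3)=C9 on either side of the C1–C10 bond of the seven-membered ring (C1, C5, C6, C7, C8, C9, C10).
- That pattern is what a cis-divinylcyclopropane with the three-membered ring C6–C7–C8 gives on [3,3] rearrangement, so C1–C10 is cut and C6–C8 reconnected.
- The cyclopropane comes from CH2 (C7) and a C6=C8 silyl dienol ether; its ketone comes from a cyclopentene aldehyde (C6) and a crotyl unit (C8, its methyl, C9, C10); the cyclopentene is 3-methylcyclopent-2-en-1-one.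
- Forward: the five-membered ring is bought, the cyclopropane is made in step 8, the seven-membered ring closes in step 9 as the cyclopropane opens, and the epoxide is added last.
- Stereochemistry: an oxazaborolidine reduction sets C4; C4 steers the carbenoid (C6, C8), and the boat transition state passes this to C1. C4 then controls C5 protonation and C6 hydride delivery, is oxidised, and is rebuilt by isopropyl addition anti to the angular methyl; the epoxide forms anti to that methyl.

Key step: step 9

Remark: atom numbers are those of the daucane skeleton (C1 methyl-bearing fusion carbon, C2 and C3 cyclopentane CH2, C4 carbinol carbon, C5 fusion CH, C6 ester carbon, C7 CH2, C8 and C9 epoxide carbons, C10 CH2 on C1). Descriptors with these locants follow from the SMILES, which define the configurations.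
Assumption: in the oxazaborolidine reduction of a 2-bromo enone the bromine-bearing alkene carbon behaves as the large group.

**Step 1**
Reactants: 1 3-methylcyclopent-2-en-1-one
Product: 3 2-bromo-3-methylcyclopent-2-en-1-one, via trans-dibromo ketone 2 (not isolated)
Conditions: Br2, CH2Cl2, 0 °C; then Et3N, 0 °C to rt
Reagents that add atoms: bromine, BrBr
Why: Ionic anti addition of bromine to the enone followed by amine-induced loss of HBr from the α-bromo ketone is the standard addition–elimination α-bromination of a cyclic enone.

**Step 2**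
Reactants: 3 2-bromo-3-methylcyclopent-2-en-1-one
Product: 4 (S)-2-bromo-3-methylcyclopent-2-en-1-ol
Conditions: (R)-2-methyl-CBS-oxazaborolidine (10 mol %), BH3·SMe2, THF, −20 °C; then MeOH
Reagents that add atoms: none
Why: Corey–Bakshi–Shibata reduction with the brominated alkene carbon as the large group should give the (S)-alcohol, which sets C4 as the centre that later relays chirality to C1, C5 and C6.

**Step 3**
Reactants: 4 (S)-2-bromo-3-methylcyclopent-2-en-1-ol
Product: 5 (S)-[(2-bromo-3-methylcyclopent-2-en-1-yl)oxy](tert-butyl)dimethylsilane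
Conditions: TBSCl, imidazole, DMF, rt
Reagents that add atoms: tert-butyldimethylsilyl chloride, CC(C)(C)[Si](C)(C)Cl
Why: Imidazole-promoted silylation of a secondary allylic alcohol leaves the stereocentre untouched and gives an ether that tolerates alkyllithiums and zinc carbenoids.

**Step 4**
Reactants: 5 (S)-[(2-bromo-3-methylcyclopent-2-en-1-yl)oxy](tert-butyl)dimethylsilane
Product: 7 (S)-5-(tert-butyldimethylsilyloxy)-2-methylcyclopent-1-ene-1-carbaldehyde, via vinyllithium 6 (not isolated)
Conditions: t-BuLi (2.1 equiv), THF, −78 °C; DMF, −78 to 0 °C; then H2O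
Reagents that add atoms: N,N-dimethylformamide, CN(C)C=O
Why: Bromine–lithium exchange gives a cyclic vinyllithium that cannot β-eliminate and should not undergo silyl migration at −78 °C, and its formylation with DMF supplies C6.

**Step 5**
Reactants: 7 (S)-5-(tert-butyldimethylsilyloxy)-2-methylcyclopent-1-ene-1-carbaldehyde; 8 but-2-enylmagnesium chloride (crotylmagnesium chloride, commercial THF solution)
Product: 9 1-[(5S)-5-(tert-butyldimethylsilyloxy)-2-methylcyclopent-1-en-1-yl]-2-methylbut-3-en-1-ol (mixture of diastereomers at C6 and C8)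
Conditions: THF, −78 °C; then aq. NH4Cl
Reagents that add atoms: none
Why: Allylic Grignard reagents add to aldehydes at their γ-carbon through a cyclic transition state (crotylation), which attaches C8 with its methyl and the C9=C10 vinyl group; both new centres are removed in steps 6 and 7.

**Step 6**
Reactants: 9 1-[(5S)-5-(tert-butyldimethylsilyloxy)-2-methylcyclopent-1-en-1-yl]-2-methylbut-3-en-1-ol
Product: 10 1-[(5S)-5-(tert-butyldimethylsilyloxy)-2-methylcyclopent-1-en-1-yl]-2-methylbut-3-en-1-one (both C8 epimers)
Conditions: Dess–Martin periodinane, NaHCO3, CH2Cl2, 0 °C to rt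
Reagents that add atoms: none
Why: Dess–Martin oxidation is neutral and base-free, so the β,γ-alkene should not move into conjugation.

**Step 7**
Reactants: 10 1-[(5S)-5-(tert-butyldimethylsilyloxy)-2-methylcyclopent-1-en-1-yl]-2-methylbut-3-en-1-one
Product: 12 (1E)-silyl dienol ether of 10 (C6 silyloxy cis to the C8 methyl; cyclopentenyl cis to vinyl), via potassium dienolate 11 (not isolated)
Conditions: KN(SiMe3)2, THF, −78 °C; TBSOTf, −78 °C; Et3N-buffered work-up
Reagents that add atoms: tert-butyldimethylsilyl trifluoromethanesulfonate, CC(C)(C)[Si](C)(C)OS(=O)(=O)C(F)(F)F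
Why: Kinetic enolate formation and O-silylation: C8–H is the only α-hydrogen and is also allylic, so the dienolate forms regiospecifically (a tiglyl ketone would also offer γ-hydrogens on the cyclopentene), and the flat vinyl group rather than the methyl group is expected to take the position cis to the bulky, twisted cyclopentenyl group (E isomer).

**Step 8**
Reactants: 12 (1E)-silyl dienol ether
Product: 13 (4S,6S,8R)-cis-divinylcyclopropane (C6 carries OTBS and the cyclopentenyl group; C8 carries methyl and vinyl; cyclopentenyl and vinyl cis)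
Conditions: Et2Zn, CH2I2, CH2Cl2, 0 °C; then pyridine, aq. NaHCO3
Reagents that add atoms: diiodomethane, ICI
Why: Simmons–Smith (Furukawa) cyclopropanation: the electrophilic zinc carbenoid attacks the most electron-rich alkene, the tetrasubstituted enol ether, adds syn so that E geometry becomes the cis relationship, and is expected to enter from the enol ether face opposite C4 in the conformer where the cyclopentene is perpendicular and the C4 silyloxy group is turned away from the C8 arm.

**Step 9**
Reactants: 13 (4S,6S,8R)-cis-divinylcyclopropane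
Product: 14 (3S,8aR)-3,4-bis(tert-butyldimethylsilyloxy)-6,8a-dimethyl-1,2,3,5,8,8a-hexahydroazulene (daucane 1R,4S; C5=C6 silyl enol ether; C8=C9 alkene; quaternary C1)
Conditions: PhMe (0.02 M, degassed), BHT (cat.), base-washed sealed tube, 110–130 °C
Reagents that add atoms: none
Why: A concerted [3,3] sigmatropic (Cope) rearrangement passes through a boat transition state with the cyclopentene C5=C1 and the vinyl C9=C10 folded over the three-membered ring; the C6–C8 bond breaks as C1–C10 forms, leaving C5=C6(OTBS) and C8=C9. The closest known reactions are the thermal divinylcyclopropane–cycloheptadiene rearrangements of siloxy vinylcyclopropanes and of 2-methylcycloalkenyl vinylcyclopropanes that give angularly methylated hydroazulenes. The seven-membered ring closes by suprafacial bonding of the two alkene termini held cis on the cyclopropane, a four-atom ring expansion of the cyclopropane rather than a cyclisation of a chain. The new stereocentre C1 is fixed by the configuration of C6 and C8, because in the only possible boat C10 reaches the cyclopentene face turned toward C8, which is the face anti to the C4 silyloxy group, so the methyl ends up cis to that group. The step needs the cis isomer, which the E enol ether and the syn carbenoid addition provide, and it has no cis alkyl C–H next to a vinyl group, so the homo-1,5-hydrogen shift cannot compete. The inward methyl on the tetrasubstituted terminus raises the barrier, hence the heating, while ring-strain release and the C6 siloxy donor drive the reaction.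

**Step 10**
Reactants: 14 hydroazulene bis-silyl ether
Product: 16 (3S,3aR,8aR)-3-hydroxy-6,8a-dimethyl-2,3,3a,5,8,8a-hexahydroazulen-4(1H)-one (trans-fused; C4–OH cis to the C1 methyl), via silyloxy ketone 15 (not isolated)
Conditions: HF·pyridine, pyridine, THF, 0 °C to rt
Reagents that add atoms: none
Why: Buffered HF desilylation: the silyl enol ether is cleaved first with protonation of C5 from the face opposite both the angular methyl and the C4 silyloxy group (trans ring fusion), and the secondary silyl ether follows more slowly.

**Step 11**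
Reactants: 16 trans-fused β-hydroxy ketone
Product: 17 (3S,3aR,4S,8aR)-6,8a-dimethyl-1,2,3,3a,4,5,8,8a-octahydroazulene-3,4-diol (C6–OH trans to the C1 methyl and to the C4–OH)
Conditions: Me4NBH(OAc)3, MeCN/AcOH (1:1), −20 to 0 °C; then aq. potassium sodium tartrate
Reagents that add atoms: none
Why: Evans–Saksena hydroxyl-directed reduction: the acetoxyborohydride bound to the C4 oxygen, which lies on the methyl-side face of the C6 carbonyl, delivers hydride to that face only and gives the 1,3-anti diol with an equatorial C6 hydroxyl.

**Step 12**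
Reactants: 17 anti diol; 18 4-methoxybenzoyl chloride
Product: 19 C6 4-methoxybenzoate of 17 with free C4 hydroxyl (daucane 1R,4S,5R,6S)
Conditions: 18 (1.05 equiv), pyridine, DMAP (cat.), CH2Cl2, −20 to 0 °C
Reagents that add atoms: none
Why: DMAP-catalysed acylation should pick the equatorial C6 hydroxyl, because the C4 hydroxyl is shielded by the cis angular methyl and the cis C5 substituent; the ester also serves as protection for the next two steps.

**Step 13**
Reactants: 19 hydroxy ester
Product: 20 C4 ketone (daucane 1R,5S,6S; β-acyloxy cyclopentanone)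
Conditions: Dess–Martin periodinane, NaHCO3, CH2Cl2, 0 °C to rt
Reagents that add atoms: none
Why: Dess–Martin oxidation of the secondary alcohol is neutral, so the β-acyloxy ketone should survive without elimination or C5 epimerisation.

**Step 14**
Reactants: 20 C4 ketone
Product: 21 tertiary alcohol (daucane 1R,4R,5S,6S; C4–OH cis to the C1 methyl, isopropyl cis to C5–H)
Conditions: i-PrMgCl, CeCl3 (dried), THF, −78 °C; then aq. NH4Cl
Reagents that add atoms: isopropylmagnesium chloride, CC(C)[Mg]Cl
Why: Organocerium 1,2-addition is weakly basic, which suppresses enolisation, β-elimination and attack on the aryl ester, and the reagent approaches the cyclopentanone from the face of C5–H, away from the angular methyl and C6.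

**Step 15**
Reactants: 21 tertiary alcohol with C8=C9 alkene
Product: 22 CNP0235939.1 (daucane 1R,4R,5S,6S,8R,9S; epoxide trans to the C1 methyl and cis to the C6 ester)
Conditions: mCPBA, NaHCO3, CH2Cl2, 0 °C
Reagents that add atoms: 3-chloroperoxybenzoic acid, OOC(=O)c1cccc(Cl)c1
Why: Peracid (Prilezhaev) epoxidation of the only alkene should occur on the face opposite the axial angular methyl, which sits over C9.

**Compound list**
1 | 3-methylcyclopent-2-en-1-one | CC1=CC(=O)CC1 | starting material
2 | trans-2,3-dibromo-3-methylcyclopentan-1-one (racemic; one enantiomer drawn) | C[C@]1(Br)CCC(=O)[C@@H]1Br | intermediate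
3 | 2-bromo-3-methylcyclopent-2-en-1-one | CC1=C(Br)C(=O)CC1 | intermediate
4 | (S)-2-bromo-3-methylcyclopent-2-en-1-ol | O[C@H]1CCC(C)=C1Br | intermediate
5 | (S)-[(2-bromo-3-methylcyclopent-2-en-1-yl)oxy](tert-butyl)dimethylsilane | CC(C)(C)[Si](C)(C)O[C@H]1CCC(C)=C1Br | intermediate
6 | [(5S)-5-(tert-butyldimethylsilyloxy)-2-methylcyclopent-1-en-1-yl]lithium | CC(C)(C)[Si](C)(C)O[C@H]1CCC(C)=C1[Li] | intermediate
7 | (S)-5-(tert-butyldimethylsilyloxy)-2-methylcyclopent-1-ene-1-carbaldehyde | CC(C)(C)[Si](C)(C)O[C@H]1CCC(C)=C1C=O | intermediate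
8 | but-2-enylmagnesium chloride (crotylmagnesium chloride) | C/C=C/C[Mg]Cl | starting material
9 | 1-[(5S)-5-(tert-butyldimethylsilyloxy)-2-methylcyclopent-1-en-1-yl]-2-methylbut-3-en-1-ol (diastereomer mixture at C6 and C8) | C=CC(C)C(O)C1=C(C)CC[C@@H]1O[Si](C)(C)C(C)(C)C | intermediate
10 | 1-[(5S)-5-(tert-butyldimethylsilyloxy)-2-methylcyclopent-1-en-1-yl]-2-methylbut-3-en-1-one (C8 epimers) | C=CC(C)C(=O)C1=C(C)CC[C@@H]1O[Si](C)(C)C(C)(C)C | intermediate
11 | potassium (1E)-1-[(5S)-5-(tert-butyldimethylsilyloxy)-2-methylcyclopent-1-en-1-yl]-2-methylbuta-1,3-dien-1-olate | C=C/C(C)=C(/[O-])C1=C(C)CC[C@@H]1O[Si](C)(C)C(C)(C)C.[K+] | intermediate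
12 | tert-butyl{[(1E)-1-[(5S)-5-(tert-butyldimethylsilyloxy)-2-methylcyclopent-1-en-1-yl]-2-methylbuta-1,3-dien-1-yl]oxy}dimethylsilane | C=C/C(C)=C(/O[Si](C)(C)C(C)(C)C)C1=C(C)CC[C@@H]1O[Si](C)(C)C(C)(C)C | intermediate
13 | tert-butyl{[(1S,2R)-1-[(5S)-5-(tert-butyldimethylsilyloxy)-2-methylcyclopent-1-en-1-yl]-2-ethenyl-2-methylcyclopropyl]oxy}dimethylsilane (cis-divinylcyclopropane) | C=C[C@@]1(C)C[C@@]1(O[Si](C)(C)C(C)(C)C)C1=C(C)CC[C@@H]1O[Si](C)(C)C(C)(C)C | intermediate
14 | (3S,8aR)-3,4-bis(tert-butyldimethylsilyloxy)-6,8a-dimethyl-1,2,3,5,8,8a-hexahydroazulene | CC(C)(C)[Si](C)(C)OC1=C2[C@@H](O[Si](C)(C)C(C)(C)C)CC[C@]2(C)CC=C(C)C1 | intermediate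
15 | (3S,3aR,8aR)-3-(tert-butyldimethylsilyloxy)-6,8a-dimethyl-2,3,3a,5,8,8a-hexahydroazulen-4(1H)-one | O=C1CC(C)=CC[C@@]2(C)CC[C@H](O[Si](C)(C)C(C)(C)C)[C@H]12 | intermediate
16 | (3S,3aR,8aR)-3-hydroxy-6,8a-dimethyl-2,3,3a,5,8,8a-hexahydroazulen-4(1H)-one | O=C1CC(C)=CC[C@@]2(C)CC[C@H](O)[C@H]12 | intermediate
17 | (3S,3aR,4S,8aR)-6,8a-dimethyl-1,2,3,3a,4,5,8,8a-octahydroazulene-3,4-diol | O[C@H]1CC(C)=CC[C@@]2(C)CC[C@H](O)[C@H]12 | intermediate
18 | 4-methoxybenzoyl chloride | COc1ccc(cc1)C(Cl)=O | starting material
19 | C6 4-methoxybenzoate of diol 17 (daucane 1R,4S,5R,6S; free C4–OH) | COc1ccc(cc1)C(=O)O[C@H]1CC(C)=CC[C@@]2(C)CC[C@H](O)[C@H]12 | intermediate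
20 | C4 ketone (daucane 1R,5S,6S) | COc1ccc(cc1)C(=O)O[C@H]1CC(C)=CC[C@@]2(C)CCC(=O)[C@H]12 | intermediate
21 | C4 isopropyl carbinol with C8=C9 alkene (daucane 1R,4R,5S,6S) | COc1ccc(cc1)C(=O)O[C@H]1CC(C)=CC[C@@]2(C)CC[C@@](O)(C(C)C)[C@H]12 | intermediate
22 | CNP0235939.1 (daucane 1R,4R,5S,6S,8R,9S) | COc1ccc(C(=O)O[C@H]2C[C@@]3(C)O[C@H]3C[C@@]3(C)CC[C@@](O)(C(C)C)[C@H]23)cc1 | target

**Totals**
Total step count: 15. Longest linear sequence: 15 steps (from 1; compounds 8 and 18 are bought).

**Steps most likely to fail**

Step 8. The carbenoid may add to the terminal vinyl group of the dienol ether instead of the hindered enol ether, the C4 centre may discriminate the two enol ether faces poorly, and zinc iodide may open the siloxycyclopropane. The face preference is the least certain prediction in the route. Because C4 is still present, a wrong-face isomer is a diastereomer and can be removed at 13 or 14. The fallback sets out from aldehyde 7 and returns at cyclopropane 13, and it removes the competing alkene. Barbier addition of the allenylzinc reagent from 3-bromobut-1-yne and Zn to 7 would give the homopropargylic alcohol F1. Dess–Martin oxidation would give the ynone F2. KN(SiMe3)2 and TBSOTf would give the enyne silyl enol ether F3, in which the rod-like alkynyl group should sit cis to the cyclopentenyl group. Et2Zn and CH2I2 can then only attack the enol ether and would give the alkynylcyclopropane F4. Semi-hydrogenation over Pd/CaCO3 poisoned with Pb(OAc)2 and quinoline would unmask the vinyl group and deliver 13.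

Step 12. Acyl transfer may also reach the C4 hydroxyl or give the diester, since both hydroxyls are secondary. The fallback sets out from hydroazulene 14 and returns at ester 19, and it never has two free hydroxyls. Bu4NF buffered with AcOH at −40 °C would cleave only the enol ether and give the silyloxy ketone 15, now isolated. LiBH(s-Bu)3 would attack the ketone from the face opposite the angular methyl and the C4 silyloxy group and give the C6-epimeric alcohol F5. Mitsunobu inversion with 4-methoxybenzoic acid, PPh3 and DIAD would give the silyl-protected ester F6, and HF·pyridine would then give 19.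

Step 14. The β-acyloxy ketone may lose 4-methoxybenzoate by base-induced elimination through the C4 enolate, may epimerise at C5, or the organometallic may attack the ester. The fallback sets out from diol 17 and returns at 21, and it carries C6 as a silyl ether through the addition. TBSCl and imidazole would silylate the less hindered C6 hydroxyl and give the silyl ether F7. Dess–Martin oxidation would give the ketone F8. i-PrMgCl with CeCl3 would give the tertiary alcohol F9. Bu4NF would give the diol F10, whose only secondary hydroxyl is then acylated with 18, pyridine and DMAP to give 21.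

**Further compounds**
F1 | step 8 | 1-[(5S)-5-(tert-butyldimethylsilyloxy)-2-methylcyclopent-1-en-1-yl]-2-methylbut-3-yn-1-ol (diastereomer mixture) | C#CC(C)C(O)C1=C(C)CC[C@@H]1O[Si](C)(C)C(C)(C)C
F2 | step 8 | 1-[(5S)-5-(tert-butyldimethylsilyloxy)-2-methylcyclopent-1-en-1-yl]-2-methylbut-3-yn-1-one | C#CC(C)C(=O)C1=C(C)CC[C@@H]1O[Si](C)(C)C(C)(C)C
F3 | step 8 | (1E)-enyne silyl enol ether (alkynyl cis to cyclopentenyl) | C#C/C(C)=C(/O[Si](C)(C)C(C)(C)C)C1=C(C)CC[C@@H]1O[Si](C)(C)C(C)(C)C
F4 | step 8 | 2-ethynyl analogue of cyclopropane 13 (cyclopentenyl cis to ethynyl) | C#C[C@@]1(C)C[C@@]1(O[Si](C)(C)C(C)(C)C)C1=C(C)CC[C@@H]1O[Si](C)(C)C(C)(C)C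
F5 | step 12 | C6-epimeric alcohol with C4 silyl ether (C6–OH cis to the C1 methyl) | O[C@@H]1CC(C)=CC[C@@]2(C)CC[C@H](O[Si](C)(C)C(C)(C)C)[C@H]12
F6 | step 12 | C6 4-methoxybenzoate with C4 silyl ether | COc1ccc(cc1)C(=O)O[C@H]1CC(C)=CC[C@@]2(C)CC[C@H](O[Si](C)(C)C(C)(C)C)[C@H]12
F7 | step 14 | C6 tert-butyldimethylsilyl ether of diol 17 | CC(C)(C)[Si](C)(C)O[C@H]1CC(C)=CC[C@@]2(C)CC[C@H](O)[C@H]12
F8 | step 14 | C4 ketone with C6 silyl ether | CC(C)(C)[Si](C)(C)O[C@H]1CC(C)=CC[C@@]2(C)CCC(=O)[C@H]12
F9 | step 14 | C4 isopropyl carbinol with C6 silyl ether | CC(C)(C)[Si](C)(C)O[C@H]1CC(C)=CC[C@@]2(C)CC[C@@](O)(C(C)C)[C@H]12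
F10 | step 14 | C4,C6 diol with isopropyl at C4 and C8=C9 alkene | O[C@H]1CC(C)=CC[C@@]2(C)CC[C@@](O)(C(C)C)[C@H]12
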